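Skeleton numbering used throughout: C1 is the quinone carbonyl carbon bonded to C8a, C2 carries the methoxy group, C4 is the second carbonyl carbon. Ring A is C1, C2, C3, C4, C4a, C8a; ring B is C4a, C5, C6, C7, C8, C8a.

## Analysis of the target

Larreantin is a 2-methoxy-1,4-naphthoquinone. Ring A carries the methoxy group at C2 and hydrogen at C3; ring B carries hydrogen at C5, a 4-hydroxy-3-methoxybenzyl group at C6, a methyl group at C7 and a 4-hydroxy-3-methoxyphenyl group at C8. There is no stereocentre: the C8–aryl bond lies between the C7 methyl group and the peri carbonyl C1, but the pendant ring has only hydrogen in its ortho positions, so no stable axis is expected and no configuration has to be controlled. The sensitive groups are the methoxyquinone (a vinylogous ester, easily reduced and open to nucleophiles and base), the two free guaiacol-type phenols (easily oxidised) and the doubly benzylic CH2 at C6. The difficulty is regiochemical: three different carbon substituents sit on the contiguous carbons C6, C7 and C8, the aryl group is wedged into the peri position, and the methoxy group must end on C2 (the side of the aryl group) and not on C3. Substitution chemistry on a preformed naphthalene cannot place these groups reliably. The strategy rests on the fact that the six carbons of ring B fall into three adjacent pairs, C4a–C5, C6–C7 and C8–C8a, each of which is an alkyne in retrosynthesis, while C4a and C8a are joined by the four-carbon chain C4–C3–C2–C1 of ring A. Two of the three alkynes can therefore be held together by ring A itself, and a ketone at C1 with a methoxy group at C2 in that tether fixes the methoxy group on the side of the aryl-bearing carbon C8.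

## Retrosynthetic reasoning

**18 ⇒ 16.** The two phenolic O–H bonds of larreantin 18 are traced back to the O–benzyl bonds of its dibenzyl ether 16. The guaiacol rings have to stay masked through the organometallic steps and, above all, through the oxidation that makes the quinone, which would attack free phenols. Benzyl ethers meet both demands and leave by hydrogenolysis. The forward step has to accept that the quinone is reduced at the same time, to the hydroquinone 17, and is restored on exposure to the atmosphere.

**16 ⇒ 15.** The C4=O bond is removed, which leads to the 2-methoxy-1-naphthol 15. A 1-naphthol with a free para position is the natural precursor of a 1,4-quinone: the hydroxyl marks C1, the para carbon becomes C4, and the methoxy group on C2 is on the correct side without any late regiochemical decision. The forward oxidation must take the para carbon C4 and not the methoxy-bearing ortho carbon C2. It meets only one free hydroxyl in the molecule.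

**15 ⇒ 14.** The CH2 between ring B and the pendant benzyloxy(methoxy)phenyl ring is traced back to the carbonyl group of the diaryl ketone 14. This costs one reduction, but as an aroyl group the C6 substituent is the large, polarising substituent of an alkyne and can steer the ring-forming step. The reduction is placed after the aromatisation of ring A for two reasons: C1 is then a phenol and the diaryl ketone is the only carbonyl left, and the electron-rich diarylmethane does not have to face the dehydrogenating agent. The forward step is an ionic hydrogenation, for which a ketone between two electron-rich rings is well suited.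

**14 ⇒ 13.** The C3=C4 double bond of the naphthol is removed, giving the 2-methoxy-1-tetralone 13. This is the oxidation level that a saturated tether delivers, and it keeps the tether free of extra functional groups. The forward step is a dehydrogenation driven by aromatisation of ring A.

**13 ⇒ 9 + 12.** Three ring-B bonds are cut at once, C4a–C8a, C5–C6 and C7–C8, which opens both rings and leaves the 1,7-diyne 9 and the alkynyl ketone 12. The cut is made here because this is the only division of ring B into three pairs in which every pair is an ordinary alkyne; the other division would make C4a–C8a a cyclic alkyne inside ring A. Of the three alkynes, the two that carry C4a and C8a are tethered by ring A without any temporary linker. The gain is both rings, three skeletal bonds and all four substituents of ring B in one operation from an open chain. The forward reaction, a metal-catalysed [2+2+2] cycloaddition, has to favour the cross-reaction over self-coupling of 9 and has to insert 12 so that its aroyl-bearing carbon bonds to C5 and its methyl-bearing carbon to C8.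

**9 ⇒ 5 + 7 (through 8).** The C1–C8a bond between the ketone and the alkyne is cut. The acyl side becomes the Weinreb amide 5 and the alkynyl side the lithium acetylide 8 of arylacetylene 7. The amide is chosen over an ester so that the addition stops at the ketone.

**5 ⇒ 4 ⇒ 3 ⇒ 1 + 2.** The C2–C3 bond is cut. The electrophile, homopropargylic bromide 2, eliminates readily and carries an acidic alkyne hydrogen, so the lithium enolate of a simple α-methoxy ester is a poor nucleophile for it. The stabilised, weakly basic anion of methoxymalonate 1 is used instead. Malonate 3 then loses one ester group to give ester 4, which is converted into amide 5.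

**7 and 12 ⇒ 6.** Both aryl-bearing pieces come from the same protected aldehyde 6: a one-carbon homologation gives alkyne 7, and addition of the propynyl Grignard reagent 10 followed by oxidation of alcohol 11 gives ketone 12.

## Alternatives that were turned down

**Alternative 1:** ring expansion of an arylindene by one carbon. The disconnection takes C7 out of ring B together with its bonds C6–C7 and C7–C8. This leaves indene A2, a 3-aryl-2-(arylmethyl)-4,5,7-trimethoxy-1H-indene with aryl = 4-benzyloxy-3-methoxyphenyl. In the forward direction a dihalocarbene would add to the tetrasubstituted double bond of A2, and dehydrobrominative opening of the cyclopropane would give the 7-bromonaphthalene A1. A methyl cross-coupling, oxidative demethylation of the trimethoxy ring to 16 and debenzylation would follow.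
- For it: the position of every substituent is fixed by classical bond formation, so there is no regiochemical gamble. Ring A arrives as a 1,2,4-trimethoxyarene that needs one oxidation instead of three redox steps. On both points this alternative is stronger than the chosen route.
- Against it: the carbene must attack a fully substituted, stilbene-like double bond flanked by an aryl and a benzyl group. The methyl group must then be forced by cross-coupling into a position between two ortho substituents. A2 itself needs a long linear sequence (indanone, benzylation, aryl addition, dehydration). The late oxidation with a tetravalent cerium salt must distinguish the trimethoxynaphthalene from two dialkoxyphenyl rings.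
- Comparison: the key step adds one carbon and closes no new ring. The chosen strategy forms both rings and the whole substitution pattern of ring B in one convergent step from two fragments of at most four steps each, and its quinone-forming oxidant meets a single free hydroxyl. The price is a regiochemical bias that is only moderate.

**Alternative 2:** dehydro-Diels–Alder reaction to an arylnaphthalene lactone. The disconnection cuts C6–C7 and C8–C8a and leads to ester A4, the 3-arylprop-2-ynyl ester of 3-(2,4,5-trimethoxyphenyl)propiolic acid. On heating, the trimethoxyphenyl alkyne would act as the diene and the second alkyne as the dienophile. This closes ring B and a five-membered lactone to give A3, with the lactone carbonyl on C6 and the OCH2 group on C7.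
- For it: the step is thermal and metal-free and belongs to a well-established reaction class. The oxygenation of ring A is again carried in from the start. On these points it is at least as strong as the chosen route.
- Against it: either arylalkyne of A4 can serve as the diene, so an isomeric lactone built on the guaiacyl ring is a structural competitor. The substituents also arrive at the wrong oxidation level. The lactone carbonyl must take up an aryl nucleophile and be reduced to CH2, and the C7–CH2–O bond must be reduced to a methyl group. Several steps therefore follow the key step before the cerium oxidation and the debenzylation.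
- Comparison: the chosen cycloaddition delivers methyl, aryl and an aroyl group that is one reduction away from the benzyl group. It builds ring A in the same step instead of requiring a pre-made trimethoxyarene.

**Alternative 3:** Catellani benzylation and methylation of ring B. The disconnection cuts the two exocyclic bonds C6–CH2 and C7–CH3 and leads to the 8-aryl-7-iodo-1,2,4-trimethoxynaphthalene A6 and the benzylic chloride A7. Palladium catalysis with a strained bicyclic alkene as transient mediator would alkylate C6 through C–H activation ortho to the iodide. A methylboron reagent would then terminate at C7 to give A5. Oxidative demethylation to 16 and debenzylation would finish.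
- For it: the iodide dictates both positions, both groups arrive at their final oxidation level, and the endgame is two steps shorter than the chosen one. On these points it is stronger.
- Against it: it does not build the skeleton. A6, with its peri aryl group next to an iodide, needs its own multistep naphthalene synthesis. The arylpalladium intermediate also has the ortho C–H bonds of the neighbouring C8 aryl ring within reach of a five-membered palladacycle. The final methyl transfer must occur at a carbon flanked by two ortho substituents and compete with direct coupling before the alkylation.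
- Comparison: the chosen strategy puts its single risk into the step that also creates the carbon framework. Its precursors are made by routine acetylide and malonate chemistry.

Key step: step 8

Remark on the chemistry: compounds 4, 5, 9, 11 and 13 are racemic. The target has no stereocentre, so this has no consequence. Compounds 1, 2, 6 and 10 are taken as catalogue items.

## Route

Step 1
Reactants: 1 dimethyl 2-methoxypropanedioate (dimethyl methoxymalonate); 2 4-bromobut-1-yne
Product: 3 dimethyl 2-(but-3-yn-1-yl)-2-methoxypropanedioate
Conditions: NaH, DMF, 0 °C; then 2 (1.5 equiv), 0 → 50 °C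
Reagents that add atoms: none
Why: Malonic ester alkylation (SN2) by a stabilised, weakly basic carbanion, which neither deprotonates the alkyne C–H nor favours E2 loss of HBr from the homopropargylic bromide as a simple ester enolate would; the excess of 2 covers what is lost by elimination.

Step 2
Reactants: 3 dimethyl 2-(but-3-yn-1-yl)-2-methoxypropanedioate
Product: 4 methyl 2-methoxyhex-5-ynoate (racemic)
Conditions: LiCl, H2O, DMSO, 150 °C
Reagents that add atoms: none
Why: Krapcho dealkoxycarbonylation: chloride demethylates one ester, the carboxylate loses CO2 and the enolate is protonated by water; the alkyne and the ether are inert under these near-neutral conditions, and C2 is formed racemic, which does not matter because it becomes sp2 in step 9.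

Step 3
Reactants: 4 methyl 2-methoxyhex-5-ynoate
Product: 5 N,2-dimethoxy-N-methylhex-5-ynamide (racemic)
Conditions: MeNH(OMe)·HCl, AlMe3, CH2Cl2, 0 °C → rt; 1 M HCl
Reagents that add atoms: N,O-dimethylhydroxylamine hydrochloride, CNOC.Cl
Why: Weinreb aminolysis of an ester by an aluminium amide formed in the flask; the α-methoxy group raises the electrophilicity of the ester and AlMe3 does not metalate the terminal alkyne at this temperature.

Step 4
Reactants: 6 4-(benzyloxy)-3-methoxybenzaldehyde (O-benzylvanillin)
Product: 7 1-(benzyloxy)-4-ethynyl-2-methoxybenzene
Conditions: MeC(O)C(N2)P(O)(OMe)2, K2CO3, MeOH, rt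
Reagents that add atoms: dimethyl (1-diazo-2-oxopropyl)phosphonate (Ohira–Bestmann reagent), CC(=O)C(=[N+]=[N-])P(=O)(OC)OC
Why: Seyferth–Gilbert homologation in the Ohira–Bestmann form: methanolysis releases the diazomethylphosphonate anion, which olefinates the aldehyde; loss of N2 and 1,2-hydrogen shift give the terminal alkyne, and the benzyl ether is untouched by the mild base.

Step 5
Reactants: 7 1-(benzyloxy)-4-ethynyl-2-methoxybenzene; 5 N,2-dimethoxy-N-methylhex-5-ynamide
Product: 9 1-[4-(benzyloxy)-3-methoxyphenyl]-4-methoxyocta-1,7-diyn-3-one (racemic), via lithium arylacetylide 8 (not isolated)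
Conditions: n-BuLi, THF, −78 °C; then 5, −78 → 0 °C; poured into cold 1 M HCl
Reagents that add atoms: none
Why: Weinreb ketone synthesis: the chelated tetrahedral adduct prevents a second addition, and the arylacetylide is a weaker base than an alkylacetylide, so it is not quenched by the terminal alkyne of 5. The acidic inverse quench protonates the liberated N,O-dimethylhydroxylamine before it can add to the new ynone in conjugate fashion.

Step 6
Reactants: 6 4-(benzyloxy)-3-methoxybenzaldehyde; 10 prop-1-yn-1-ylmagnesium bromide (CH3C≡CMgBr, THF solution)
Product: 11 1-[4-(benzyloxy)-3-methoxyphenyl]but-2-yn-1-ol (racemic)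
Conditions: THF, 0 °C → rt; sat. NH4Cl
Reagents that add atoms: none
Why: Grignard 1,2-addition of an alkynylmagnesium halide to a non-enolisable aromatic aldehyde; the new carbinol centre is racemic and is oxidised away in the next step.

Step 7
Reactants: 11 1-[4-(benzyloxy)-3-methoxyphenyl]but-2-yn-1-ol
Product: 12 1-[4-(benzyloxy)-3-methoxyphenyl]but-2-yn-1-one
Conditions: MnO2, CH2Cl2, rt
Reagents that add atoms: none
Why: MnO2 oxidation of an alcohol that is both benzylic and propargylic, the most reactive substrate class for this reagent; ethers and the alkyne are inert.

Step 8
Reactants: 9 1-[4-(benzyloxy)-3-methoxyphenyl]-4-methoxyocta-1,7-diyn-3-one; 12 1-[4-(benzyloxy)-3-methoxyphenyl]but-2-yn-1-one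
Product: 13 6-[4-(benzyloxy)-3-methoxybenzoyl]-8-[4-(benzyloxy)-3-methoxyphenyl]-2-methoxy-7-methyl-3,4-dihydronaphthalen-1(2H)-one (racemic)
Conditions: Cp*RuCl(cod) (10 mol %), 12 (3 equiv), ClCH2CH2Cl, 60 °C, 9 added over 8 h by syringe pump, Ar
Reagents that add atoms: none
Why: Transition-metal-catalysed [2+2+2] cycloaddition of a tethered diyne with a monoalkyne, the closest known type being the Cp*RuCl-catalysed union of 1,6- and 1,7-diynes, carbonyl-conjugated ones included, with alkynes. After loss of cod the divalent ruthenium fragment binds both alkynes of 9 and couples them oxidatively to a ruthenacyclopentatriene; this forms C4a–C8a and closes ring A as the six-membered carbocycle fused to the metallacycle, each alkyne lying exo to the new ring. Alkyne 12 then adds across the less hindered Ru=C5 unit (formal [2+2], new bond C5–C6), the metallacycle expands to a seven-membered ruthenacycle, and reductive elimination forms C7–C8, closing ring B as the benzene ring and returning divalent ruthenium. No stereocentre is created; C2 of 9 is carried through untouched as a racemate. Two selectivities are needed. Cross-reaction over self-reaction is sought by keeping 9 at low stationary concentration in an excess of 12, which as an internal alkyne does not trimerise readily and can be recovered. For the orientation of 12, the carbon bearing the large aroyl group should bond to the unsubstituted carbene carbon C5 while the methyl-bearing carbon sits on the crowded Cp*Ru centre and ends next to the aryl-bearing C8. This is the steric rule that gives meta products with terminal alkynes, and the polarisation of the ynone (its α-carbon towards the electrophilic carbene carbon) should act in the same sense; the bias is expected to be real but moderate, so the 6-methyl-7-aroyl isomer is the by-product to be separated.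

Step 9
Reactants: 13 6-[4-(benzyloxy)-3-methoxybenzoyl]-8-[4-(benzyloxy)-3-methoxyphenyl]-2-methoxy-7-methyl-3,4-dihydronaphthalen-1(2H)-one
Product: 14 6-[4-(benzyloxy)-3-methoxybenzoyl]-8-[4-(benzyloxy)-3-methoxyphenyl]-2-methoxy-7-methylnaphthalen-1-ol
Conditions: DDQ (1.2 equiv), 1,4-dioxane, 100 °C
Reagents that add atoms: none
Why: Quinone dehydrogenation of a 1-tetralone: DDQ abstracts hydride from C3 of the electron-rich enol C1(OH)=C2(OMe), and the resulting 4H-dienone tautomerises to the naphthol. The C6 aroyl group, conjugated with the C2 methoxy group, lowers the oxidation potential of the product and should protect it from further oxidation; no diarylmethane is present yet.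

Step 10
Reactants: 14 6-[4-(benzyloxy)-3-methoxybenzoyl]-8-[4-(benzyloxy)-3-methoxyphenyl]-2-methoxy-7-methylnaphthalen-1-ol
Product: 15 6-[4-(benzyloxy)-3-methoxybenzyl]-8-[4-(benzyloxy)-3-methoxyphenyl]-2-methoxy-7-methylnaphthalen-1-ol
Conditions: Et3SiH, CF3CO2H, CH2Cl2, 0 °C → rt
Reagents that add atoms: none
Why: Ionic hydrogenation of a diaryl ketone: protonation and hydride transfer give the carbinol, which ionises to a diarylmethyl cation stabilised by the para-benzyloxy ring and by the 2-methoxynaphthalene unit and takes a second hydride. Aryl benzyl ethers and the naphthol should survive brief exposure to the acid at or below room temperature.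

Step 11
Reactants: 15 6-[4-(benzyloxy)-3-methoxybenzyl]-8-[4-(benzyloxy)-3-methoxyphenyl]-2-methoxy-7-methylnaphthalen-1-ol
Product: 16 6-[4-(benzyloxy)-3-methoxybenzyl]-8-[4-(benzyloxy)-3-methoxyphenyl]-2-methoxy-7-methylnaphthalene-1,4-dione (larreantin dibenzyl ether)
Conditions: (KSO3)2NO (2.5 equiv), KH2PO4, acetone–H2O, rt
Reagents that add atoms: potassium nitrosodisulfonate (KSO3)2NO, [K+].[K+].[O]N(S(=O)(=O)[O-])S(=O)(=O)[O-]
Why: Teuber oxidation: the nitroxyl radical takes the phenolic hydrogen, a second equivalent couples at the free para carbon C4, and loss of the imidodisulfonate gives the 1,4-quinone. The reagent reacts only with the single free hydroxyl, so the benzyl-protected rings and the diarylmethane are not touched.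

Step 12
Reactants: 16 6-[4-(benzyloxy)-3-methoxybenzyl]-8-[4-(benzyloxy)-3-methoxyphenyl]-2-methoxy-7-methylnaphthalene-1,4-dione
Product: 18 larreantin, via debenzylated hydroquinone 17 (not isolated)
Conditions: H2 (1 atm), Pd/C, EtOAc–MeOH, rt; filtration; air, rt
Reagents that add atoms: none
Why: Catalytic hydrogenolysis of the two aryl benzyl ethers, with reversible reduction of the quinone to the hydroquinone; the electron-rich 2-methoxynaphthalene-1,4-diol is re-oxidised by air after removal of the catalyst, conditions too mild to affect the free guaiacol rings.

## Compound list

1 | dimethyl 2-methoxypropanedioate (dimethyl methoxymalonate) | COC(C(=O)OC)C(=O)OC | starting material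
2 | 4-bromobut-1-yne | C#CCCBr | starting material
3 | dimethyl 2-(but-3-yn-1-yl)-2-methoxypropanedioate | COC(CCC#C)(C(=O)OC)C(=O)OC | intermediate
4 | methyl 2-methoxyhex-5-ynoate (racemic) | COC(CCC#C)C(=O)OC | intermediate
5 | N,2-dimethoxy-N-methylhex-5-ynamide (racemic) | COC(CCC#C)C(=O)N(C)OC | intermediate
6 | 4-(benzyloxy)-3-methoxybenzaldehyde | COc1cc(C=O)ccc1OCc1ccccc1 | starting material
7 | 1-(benzyloxy)-4-ethynyl-2-methoxybenzene | C#Cc1ccc(OCc2ccccc2)c(OC)c1 | intermediate
8 | lithium [4-(benzyloxy)-3-methoxyphenyl]acetylide | [Li]C#Cc1ccc(OCc2ccccc2)c(OC)c1 | intermediate (not isolated)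
9 | 1-[4-(benzyloxy)-3-methoxyphenyl]-4-methoxyocta-1,7-diyn-3-one (racemic) | COC(CCC#C)C(=O)C#Cc1ccc(OCc2ccccc2)c(OC)c1 | intermediate
10 | prop-1-yn-1-ylmagnesium bromide | CC#C[Mg]Br | starting material
11 | 1-[4-(benzyloxy)-3-methoxyphenyl]but-2-yn-1-ol (racemic) | CC#CC(O)c1ccc(OCc2ccccc2)c(OC)c1 | intermediate
12 | 1-[4-(benzyloxy)-3-methoxyphenyl]but-2-yn-1-one | CC#CC(=O)c1ccc(OCc2ccccc2)c(OC)c1 | intermediate
13 | 6-[4-(benzyloxy)-3-methoxybenzoyl]-8-[4-(benzyloxy)-3-methoxyphenyl]-2-methoxy-7-methyl-3,4-dihydronaphthalen-1(2H)-one (racemic) | COC1CCc2cc(C(=O)c3ccc(OCc4ccccc4)c(OC)c3)c(C)c(-c3ccc(OCc4ccccc4)c(OC)c3)c2C1=O | intermediate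
14 | 6-[4-(benzyloxy)-3-methoxybenzoyl]-8-[4-(benzyloxy)-3-methoxyphenyl]-2-methoxy-7-methylnaphthalen-1-ol | COc1ccc2cc(C(=O)c3ccc(OCc4ccccc4)c(OC)c3)c(C)c(-c3ccc(OCc4ccccc4)c(OC)c3)c2c1O | intermediate
15 | 6-[4-(benzyloxy)-3-methoxybenzyl]-8-[4-(benzyloxy)-3-methoxyphenyl]-2-methoxy-7-methylnaphthalen-1-ol | COc1ccc2cc(Cc3ccc(OCc4ccccc4)c(OC)c3)c(C)c(-c3ccc(OCc4ccccc4)c(OC)c3)c2c1O | intermediate
16 | 6-[4-(benzyloxy)-3-methoxybenzyl]-8-[4-(benzyloxy)-3-methoxyphenyl]-2-methoxy-7-methylnaphthalene-1,4-dione | COC1=CC(=O)c2cc(Cc3ccc(OCc4ccccc4)c(OC)c3)c(C)c(-c3ccc(OCc4ccccc4)c(OC)c3)c2C1=O | intermediate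
17 | 6-(4-hydroxy-3-methoxybenzyl)-8-(4-hydroxy-3-methoxyphenyl)-2-methoxy-7-methylnaphthalene-1,4-diol | COc1cc(O)c2cc(Cc3ccc(O)c(OC)c3)c(C)c(-c3ccc(O)c(OC)c3)c2c1O | intermediate (not isolated)
18 | larreantin, 6-(4-hydroxy-3-methoxybenzyl)-8-(4-hydroxy-3-methoxyphenyl)-2-methoxy-7-methylnaphthalene-1,4-dione | COC1=CC(=O)c2cc(Cc3ccc(O)c(OC)c3)c(C)c(-c3ccc(O)c(OC)c3)c2C1=O | target

## Step count and least certain steps

Total step count: 12. Longest linear sequence: 9 steps (steps 1, 2, 3, 5, 8, 9, 10, 11, 12).

**Step 8 (key step).** Two processes threaten it.
- Self-coupling: the terminal alkyne of a second molecule of 9 is a better partner for the ruthenacycle than the internal alkyne 12, because the Cp*-bearing metal discriminates against internal alkynes. Oligomers of 9 could then dominate despite slow addition.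
- Reversed orientation: insertion of 12 the other way round would place the aroyl group next to the aryl group, because methyl and aroyl differ less in size than hydrogen and a substituent do.

The fallback sets out from 9 and replaces 12 by the propargylic alcohol 11 under the same Cp*RuCl(cod) catalysis. This should give 6-{[4-(benzyloxy)-3-methoxyphenyl](hydroxy)methyl}-8-[4-(benzyloxy)-3-methoxyphenyl]-2-methoxy-7-methyl-3,4-dihydronaphthalen-1(2H)-one F1 as a mixture of diastereomers that converge. The sp3 carbinol carbon with its aryl and hydroxyl groups is much larger than methyl, which should sharpen the steric bias. The alcohol is also a better π-donor towards the electrophilic ruthenacycle than the ynone, and its hydroxyl can hydrogen-bond to the chloride ligand. Oxidation of F1 with MnO2 in CH2Cl2, as in step 7, returns to the route at 13.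

**Step 9.** The enolisation of the C1 ketone, which is shielded by the peri aryl group, may be slow. Forcing conditions could then lead to further oxidation of the naphthol as it forms, or to attack on the benzyl ethers. The fallback sets out from 13 and separates enolisation from oxidation. TMSOTf and Et3N in CH2Cl2 at 0 °C give the trimethylsilyl enol ether F2 of 13. Pd(OAc)2 in MeCN at room temperature (Saegusa–Ito oxidation) then forms the palladium enolate at C2; β-hydride elimination from C3 and tautomerisation return to the route at 14.

**Step 11.** The second nitroxyl radical may couple at the methoxy-bearing ortho carbon C2 instead of C4, which would end in loss of the methoxy group and an ortho-quinone. The lipophilic substrate may also react sluggishly in the aqueous medium. The fallback sets out from 15 and uses a two-electron oxidation in organic solvent. PhI(OAc)2 in MeOH at 0 °C should give the para-quinone monoketal 6-[4-(benzyloxy)-3-methoxybenzyl]-8-[4-(benzyloxy)-3-methoxyphenyl]-2,4,4-trimethoxy-7-methylnaphthalen-1(4H)-one F3. Hydrolysis of the ketal with 1 M HCl in acetone returns to the route at 16.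

**Step 1.** Elimination of HBr from 2 to the volatile enyne may outrun substitution, because the methoxymalonate anion is tertiary and more basic than an unsubstituted malonate anion. The fallback sets out from 1 and avoids the halide. Michael addition of 1 to acrolein (catalytic NaOMe, MeOH, 0 °C) gives dimethyl 2-methoxy-2-(3-oxopropyl)propanedioate F4. Its aldehyde is converted into the terminal alkyne with the Ohira–Bestmann reagent (K2CO3, MeOH, rt, as in step 4), which returns to the route at 3.

**Step 12.** The debenzylation may stay incomplete if the quinone–hydroquinone pair occupies the catalyst surface. The re-oxidation by air may also be accompanied by oxidative degradation of the freed guaiacol rings. The fallback sets out from 16 and avoids all redox chemistry: BCl3 with pentamethylbenzene as cation scavenger in CH2Cl2 at −78 °C, then a MeOH quench, cleaves the aryl benzyl ethers (assisted by chelation to the neighbouring methoxy groups) and gives 18 directly. No new compound lies on this path.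

## Further compounds

F1 | step 8 | 6-{[4-(benzyloxy)-3-methoxyphenyl](hydroxy)methyl}-8-[4-(benzyloxy)-3-methoxyphenyl]-2-methoxy-7-methyl-3,4-dihydronaphthalen-1(2H)-one (mixture of diastereomers) | COC1CCc2cc(C(O)c3ccc(OCc4ccccc4)c(OC)c3)c(C)c(-c3ccc(OCc4ccccc4)c(OC)c3)c2C1=O
F2 | step 9 | [3-(benzyloxy)-4-methoxy... trimethylsilyl enol ether of 13: {6-[4-(benzyloxy)-3-methoxybenzoyl]-8-[4-(benzyloxy)-3-methoxyphenyl]-2-methoxy-7-methyl-3,4-dihydronaphthalen-1-yl}oxy(trimethyl)silane | COC1=C(O[Si](C)(C)C)c2c(cc(C(=O)c3ccc(OCc4ccccc4)c(OC)c3)c(C)c2-c2ccc(OCc3ccccc3)c(OC)c2)CC1
F3 | step 11 | 6-[4-(benzyloxy)-3-methoxybenzyl]-8-[4-(benzyloxy)-3-methoxyphenyl]-2,4,4-trimethoxy-7-methylnaphthalen-1(4H)-one | COC1=CC(OC)(OC)c2cc(Cc3ccc(OCc4ccccc4)c(OC)c3)c(C)c(-c3ccc(OCc4ccccc4)c(OC)c3)c2C1=O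
F4 | step 1 | dimethyl 2-methoxy-2-(3-oxopropyl)propanedioate | COC(CCC=O)(C(=O)OC)C(=O)OC
F0 | step 12 | none | none
A1 | alternative 1 | 8-[4-(benzyloxy)-3-methoxyphenyl]-6-[4-(benzyloxy)-3-methoxybenzyl]-7-bromo-1,2,4-trimethoxynaphthalene | COc1cc(OC)c2cc(Cc3ccc(OCc4ccccc4)c(OC)c3)c(Br)c(-c3ccc(OCc4ccccc4)c(OC)c3)c2c1OC
A2 | alternative 1 | 3-[4-(benzyloxy)-3-methoxyphenyl]-2-[4-(benzyloxy)-3-methoxybenzyl]-4,5,7-trimethoxy-1H-indene | COc1cc(OC)c2CC(Cc3ccc(OCc4ccccc4)c(OC)c3)=C(c3ccc(OCc4ccccc4)c(OC)c3)c2c1OC
A3 | alternative 2 | 4-[4-(benzyloxy)-3-methoxyphenyl]-5,6,8-trimethoxynaphtho[2,3-c]furan-1(3H)-one | COc1cc(OC)c2cc3C(=O)OCc3c(-c3ccc(OCc4ccccc4)c(OC)c3)c2c1OC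
A4 | alternative 2 | 3-[4-(benzyloxy)-3-methoxyphenyl]prop-2-yn-1-yl 3-(2,4,5-trimethoxyphenyl)prop-2-ynoate | COc1cc(OC)c(C#CC(=O)OCC#Cc2ccc(OCc3ccccc3)c(OC)c2)cc1OC
A5 | alternative 3 | 8-[4-(benzyloxy)-3-methoxyphenyl]-6-[4-(benzyloxy)-3-methoxybenzyl]-1,2,4-trimethoxy-7-methylnaphthalene | COc1cc(OC)c2cc(Cc3ccc(OCc4ccccc4)c(OC)c3)c(C)c(-c3ccc(OCc4ccccc4)c(OC)c3)c2c1OC
A6 | alternative 3 | 8-[4-(benzyloxy)-3-methoxyphenyl]-7-iodo-1,2,4-trimethoxynaphthalene | COc1cc(OC)c2ccc(I)c(-c3ccc(OCc4ccccc4)c(OC)c3)c2c1OC
A7 | alternative 3 | 1-(benzyloxy)-4-(chloromethyl)-2-methoxybenzene | COc1cc(CCl)ccc1OCc1ccccc1
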